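The route rests on cutting the C7''–C8'' bond in ring A of the 4-hydroxyphenyl flavone (unit 2). That ring is a phloroglucinol in which C6'', the atom bonded to C8 of the acacetin half (unit 1), sits between the oxygen-bearing C5'' and C7''; it is therefore the Claisen fold of a β-keto ester branched at C6''. The key step closes ring A onto a preformed 4-pyranone (ring C of unit 2) in one operation, forming C7''–C8'' and releasing the 5'',7''-diol. Its precursor is a methyl α-(flavon-8-yl)-β-keto ester whose ketone sits on C3 of a 6-aryl-2-methyl-4-pyranone, made by C-acylation of a flavon-8-ylacetate.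

Key step: step 7

Assumption: the target SMILES carries no descriptor for the hindered C8–C6'' biaryl axis, so 13 and 14 are made without control of axial configuration (racemic if the axis is configurationally stable).

Step 1
Reactants: 1 acacetin [5,7-dihydroxy-2-(4-methoxyphenyl)chromen-4-one]
Product: 2 5,7-bis(benzyloxy)-2-(4-methoxyphenyl)chromen-4-one
Conditions: BnBr (2.6 equiv), K2CO3, Bu4NI (cat.), DMF, 80 °C
Reagents that add atoms: benzyl bromide, BrCc1ccccc1
Why: Williamson ether synthesis; the 7-OH reacts readily and the chelated 5-OH should follow under forcing conditions (excess halide, iodide catalysis, heat), while the 4'-methyl ether and the pyranone ring are inert to carbonate.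

Step 2
Reactants: 2 5,7-bis(benzyloxy)-2-(4-methoxyphenyl)chromen-4-one
Product: 3 5,7-bis(benzyloxy)-8-iodo-2-(4-methoxyphenyl)chromen-4-one
Conditions: I2 (1.05 equiv), CF3CO2Ag (1.05 equiv), CH2Cl2, 0 °C to rt, dark
Reagents that add atoms: iodine, II
Why: Electrophilic aromatic iodination by the trifluoroacetyl hypoiodite formed from I2 and CF3CO2Ag; with both ring A oxygens alkylated, a 5,7-dialkoxyflavone should react at C8 (a free 5-OH would instead steer the halogen to C6), and one equivalent avoids the 6,8-diiodide.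

Step 3
Reactants: 3 5,7-bis(benzyloxy)-8-iodo-2-(4-methoxyphenyl)chromen-4-one
Product: 4 methyl 2-[5,7-bis(benzyloxy)-2-(4-methoxyphenyl)-4-oxochromen-8-yl]acetate
Conditions: BrZnCH2CO2Me (2.5 equiv; from BrCH2CO2Me, Zn, Me3SiCl cat., THF), Pd2(dba)3 (2.5 mol%), XPhos (10 mol%), THF, 60 °C
Reagents that add atoms: bromo(2-methoxy-2-oxoethyl)zinc, COC(=O)C[Zn]Br
Why: Negishi-type coupling of a Reformatsky zinc enolate with the aryl iodide (palladium-catalysed α-arylation of an acetate); the bulky biarylphosphine on zerovalent palladium promotes oxidative addition and reductive elimination at the doubly ortho-substituted C8, and the neutral zinc enolate spares the flavone carbonyl and the benzyl ethers.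

Step 4
Reactants: 5 3-[4-(benzyloxy)phenyl]prop-2-ynoic acid; 6 tert-butyl 3-oxobutanoate (tert-butyl acetoacetate)
Product: 9 tert-butyl 6-[4-(benzyloxy)phenyl]-2-methyl-4-oxopyran-3-carboxylate, via arylpropynoyl chloride 7 (not isolated), via acyclic C-acylated tricarbonyl 8 (not isolated)
Conditions: (i) 5, (COCl)2, DMF (cat.), CH2Cl2, 0 °C to rt; (ii) 6, MgCl2, pyridine, CH2Cl2, 0 °C to rt; (iii) aq. HCl wash, then Et3N, CH2Cl2, rt
Reagents that add atoms: none
Why: Chelation-controlled C-acylation of the magnesium enolate of the β-keto ester by the ynoyl chloride, followed by 6-endo-dig oxa-Michael addition of the acetyl enol oxygen (more nucleophilic than the ester oxygen) to the ynone, a polarity-matched closure that places the methyl group at C2 and the ester at C3 of the 4-pyranone.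

Step 5
Reactants: 9 tert-butyl 6-[4-(benzyloxy)phenyl]-2-methyl-4-oxopyran-3-carboxylate
Product: 10 6-[4-(benzyloxy)phenyl]-2-methyl-4-oxopyran-3-carboxylic acid
Conditions: CF3CO2H/CH2Cl2 (1:3), 0 °C to rt
Reagents that add atoms: none
Why: Acid-mediated cleavage of the tert-butyl ester (E1 loss of 2-methylpropene) avoids hydroxide, which would open the pyranone by attack at C2 or C6; the aryl benzyl ether should tolerate brief exposure to CF3CO2H, and a 4-pyranone-3-carboxylic acid does not decarboxylate at room temperature.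

Step 6
Reactants: 4 methyl 2-[5,7-bis(benzyloxy)-2-(4-methoxyphenyl)-4-oxochromen-8-yl]acetate; 10 6-[4-(benzyloxy)phenyl]-2-methyl-4-oxopyran-3-carboxylic acid
Product: 12 racemic methyl 2-[5,7-bis(benzyloxy)-2-(4-methoxyphenyl)-4-oxochromen-8-yl]-3-{6-[4-(benzyloxy)phenyl]-2-methyl-4-oxopyran-3-yl}-3-oxopropanoate, via pyranone-3-carbonyl chloride 11 (not isolated)
Conditions: (i) 10, (COCl)2, DMF (cat.), CH2Cl2, 0 °C to rt, evaporate; (ii) 4, LiN(SiMe3)2 (2.1 equiv), THF, −78 °C, then 11 in THF, −78 °C; aq. NH4Cl at −78 °C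
Reagents that add atoms: none
Why: Crossed Claisen-type C-acylation of the lithium enolate of the arylacetate by the acid chloride; the second equivalent of base converts the more acidic product into its enolate, which stops double acylation, and the cold quench prevents premature reaction at the pyranone methyl group.

Step 7
Reactants: 12 racemic methyl 2-[5,7-bis(benzyloxy)-2-(4-methoxyphenyl)-4-oxochromen-8-yl]-3-{6-[4-(benzyloxy)phenyl]-2-methyl-4-oxopyran-3-yl}-3-oxopropanoate
Product: 13 5,7-bis(benzyloxy)-8-{2-[4-(benzyloxy)phenyl]-5,7-dihydroxy-4-oxochromen-6-yl}-2-(4-methoxyphenyl)chromen-4-one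
Conditions: LiN(SiMe3)2 (3.5 equiv), THF, −78 °C to rt; then 1 M HCl
Reagents that add atoms: none
Why: Proposed new method: LiN(SiMe3)2 first converts the α-aryl β-keto ester of 12 into its chelated lithium enolate and then removes a proton from the pyranone 2-methyl group, which is vinylogous to the ring carbonyl; the CH2 terminus of this dienolate (future C8'') adds to the ester carbonyl (future C7''), methoxide leaves, and the cyclohexadienone so formed tautomerises at once to the 5'',7''-diphenoxide, an aromatisation that should make the closure irreversible even though the ester is deactivated as an enolate. The closest known reaction types are the polyanion Claisen cyclisation of 3,5,7-triketo esters to acylphloroglucinols and the lateral lithiation of 2-methyl-4-pyranones by amide bases followed by C-acylation; joining the two inside one molecule is the new element. Ring A of unit 2 closes in a 6-(enolendo)-exo-trig mode, which is a favoured closure for enolates. No stereocentre is set: the labile α-centre of 12 becomes the aromatic C6'' and the hindered C8–C6'' axis forms without control. The step needs attack by the methylene carbon in preference to O-acylation through the pyranone carbonyl oxygen; only the carbon pathway can aromatise, whereas the enol lactone from oxygen attack is reopened by methoxide, and the hexamethyldisilazide is too weak and too hindered to metalate C3 of either flavone or to add at C2. Linkage isomers cannot arise, because the carbon that holds unit 1 in 12 already has on either side the two carbonyl carbons destined to be C5'' and C7''.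

Step 8
Reactants: 13 5,7-bis(benzyloxy)-8-{2-[4-(benzyloxy)phenyl]-5,7-dihydroxy-4-oxochromen-6-yl}-2-(4-methoxyphenyl)chromen-4-one
Product: 14 8-[5,7-dihydroxy-2-(4-hydroxyphenyl)-4-oxochromen-6-yl]-5,7-dihydroxy-2-(4-methoxyphenyl)chromen-4-one (CNP0310322.0)
Conditions: H2 (1 atm), Pd/C (10% Pd), THF/MeOH, rt
Reagents that add atoms: none
Why: Catalytic hydrogenolysis of the three aryl benzyl ethers; the aryl methyl ether is inert, and the C2=C3 bonds of both flavones, being part of aryl-conjugated 4-pyranone rings, should be reduced much more slowly at 1 atm, so the reaction is stopped once the benzyl groups are gone.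

Compound list
1 | acacetin, 5,7-dihydroxy-2-(4-methoxyphenyl)chromen-4-one | COc1ccc(-c2cc(=O)c3c(O)cc(O)cc3o2)cc1 | starting material
2 | 5,7-bis(benzyloxy)-2-(4-methoxyphenyl)chromen-4-one | COc1ccc(-c2cc(=O)c3c(OCc4ccccc4)cc(OCc4ccccc4)cc3o2)cc1 | intermediate
3 | 5,7-bis(benzyloxy)-8-iodo-2-(4-methoxyphenyl)chromen-4-one | COc1ccc(-c2cc(=O)c3c(OCc4ccccc4)cc(OCc4ccccc4)c(I)c3o2)cc1 | intermediate
4 | methyl 2-[5,7-bis(benzyloxy)-2-(4-methoxyphenyl)-4-oxochromen-8-yl]acetate | COC(=O)Cc1c(OCc2ccccc2)cc(OCc2ccccc2)c2c(=O)cc(-c3ccc(OC)cc3)oc12 | intermediate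
5 | 3-[4-(benzyloxy)phenyl]prop-2-ynoic acid | O=C(O)C#Cc1ccc(OCc2ccccc2)cc1 | starting material
6 | tert-butyl 3-oxobutanoate | CC(=O)CC(=O)OC(C)(C)C | starting material
7 | 3-[4-(benzyloxy)phenyl]prop-2-ynoyl chloride | O=C(Cl)C#Cc1ccc(OCc2ccccc2)cc1 | intermediate
8 | tert-butyl 2-acetyl-5-[4-(benzyloxy)phenyl]-3-oxopent-4-ynoate (racemic, largely enolised) | CC(=O)C(C(=O)OC(C)(C)C)C(=O)C#Cc1ccc(OCc2ccccc2)cc1 | intermediate
9 | tert-butyl 6-[4-(benzyloxy)phenyl]-2-methyl-4-oxopyran-3-carboxylate | Cc1oc(-c2ccc(OCc3ccccc3)cc2)cc(=O)c1C(=O)OC(C)(C)C | intermediate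
10 | 6-[4-(benzyloxy)phenyl]-2-methyl-4-oxopyran-3-carboxylic acid | Cc1oc(-c2ccc(OCc3ccccc3)cc2)cc(=O)c1C(=O)O | intermediate
11 | 6-[4-(benzyloxy)phenyl]-2-methyl-4-oxopyran-3-carbonyl chloride | Cc1oc(-c2ccc(OCc3ccccc3)cc2)cc(=O)c1C(=O)Cl | intermediate
12 | methyl 2-[5,7-bis(benzyloxy)-2-(4-methoxyphenyl)-4-oxochromen-8-yl]-3-{6-[4-(benzyloxy)phenyl]-2-methyl-4-oxopyran-3-yl}-3-oxopropanoate (racemic at the enolisable α-carbon) | COC(=O)C(C(=O)c1c(C)oc(-c2ccc(OCc3ccccc3)cc2)cc1=O)c1c(OCc2ccccc2)cc(OCc2ccccc2)c2c(=O)cc(-c3ccc(OC)cc3)oc12 | intermediate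
13 | 5,7-bis(benzyloxy)-8-{2-[4-(benzyloxy)phenyl]-5,7-dihydroxy-4-oxochromen-6-yl}-2-(4-methoxyphenyl)chromen-4-one (axis not controlled) | COc1ccc(-c2cc(=O)c3c(OCc4ccccc4)cc(OCc4ccccc4)c(-c4c(O)cc5oc(-c6ccc(OCc7ccccc7)cc6)cc(=O)c5c4O)c3o2)cc1 | intermediate
14 | 8-[5,7-dihydroxy-2-(4-hydroxyphenyl)-4-oxochromen-6-yl]-5,7-dihydroxy-2-(4-methoxyphenyl)chromen-4-one (axis not controlled) | COc1ccc(-c2cc(=O)c3c(O)cc(O)c(-c4c(O)cc5oc(-c6ccc(O)cc6)cc(=O)c5c4O)c3o2)cc1 | target

Total step count: 8
Longest linear sequence: 6 steps (steps 1, 2, 3, 6, 7 and 8, from acacetin 1)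

Steps most likely to fail

1. Step 7. The dianion may fail to close because the ester carbonyl is deactivated as part of the enolate. Reversible O-acylation, retro-Claisen cleavage of the keto ester by the liberated methoxide, or opening of the pyranone ring could then outrun C–C bond formation. The fallback uses known chemistry, a Suzuki–Miyaura union of two finished flavones; it sets out from 3 and comes back to the route at 14. Miyaura borylation of 3 (B2pin2, PdCl2(dppf), KOAc, dioxane, 90 °C) should give 5,7-bis(benzyloxy)-2-(4-methoxyphenyl)-8-(4,4,5,5-tetramethyl-1,3,2-dioxaborolan-2-yl)chromen-4-one F1. Commercial apigenin is benzylated at O7 and O4' (BnBr, K2CO3, acetone, reflux) to 7-(benzyloxy)-2-[4-(benzyloxy)phenyl]-5-hydroxychromen-4-one F2. Iodination at C6 under the direction of the free 5-OH (BnMe3N ICl2, CaCO3, CH2Cl2/MeOH, rt) gives 7-(benzyloxy)-2-[4-(benzyloxy)phenyl]-5-hydroxy-6-iodochromen-4-one F3, and benzylation at O5 (BnBr, K2CO3, DMF, 80 °C) gives 5,7-bis(benzyloxy)-2-[4-(benzyloxy)phenyl]-6-iodochromen-4-one F4. Coupling of F1 with F4 (Pd(OAc)2, SPhos, K3PO4, toluene/H2O, 100 °C) would give 5,7-bis(benzyloxy)-8-{5,7-bis(benzyloxy)-2-[4-(benzyloxy)phenyl]-4-oxochromen-6-yl}-2-(4-methoxyphenyl)chromen-4-one F5. Hydrogenolysis of F5 under the conditions of step 8 delivers 14.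

2. Step 6. Proton transfer from the acidic 2-methyl group of the acid chloride to the hindered ester enolate, O-acylation, or slow reaction at the doubly ortho-flanked benzylic carbon may erode C-acylation. The fallback forms the C6''–C8 bond last instead of the C5''–C6'' bond; it sets out from 10 and 3 and comes back at 12. Acid chloride 11, made from 10 as in step 6, is homologated by decarboxylative acylation of potassium methyl malonate (MgCl2, Et3N, MeCN, 0 °C to rt) to methyl 3-{6-[4-(benzyloxy)phenyl]-2-methyl-4-oxopyran-3-yl}-3-oxopropanoate F6. Its active methylene is then arylated by iodide 3 under copper catalysis (CuI, L-proline, Cs2CO3, DMSO, 40–50 °C) to give 12. The temperature is kept low to limit deacylation of the product.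

3. Step 3. Oxidative addition or transmetalation at the C8–I bond, which is flanked by two oxygen substituents, may be sluggish, so that protodeiodination and self-condensation of the zinc enolate take over. The fallback replaces cross-coupling by sigmatropic C-allylation and oxidative degradation; it sets out from 1 and comes back at 4. Compound 1 is allylated at O7 (allyl bromide, K2CO3, acetone, reflux) to 5-hydroxy-2-(4-methoxyphenyl)-7-(prop-2-enyloxy)chromen-4-one F7. Aromatic Claisen rearrangement (N,N-diethylaniline, 200 °C) should deliver mainly the C8 isomer 5,7-dihydroxy-2-(4-methoxyphenyl)-8-(prop-2-enyl)chromen-4-one F8, with any C6 isomer removed by chromatography. Dibenzylation as in step 1 gives 5,7-bis(benzyloxy)-2-(4-methoxyphenyl)-8-(prop-2-enyl)chromen-4-one F9. Lemieux–Johnson cleavage (OsO4 cat., NaIO4, 2,6-lutidine, dioxane/H2O) gives 2-[5,7-bis(benzyloxy)-2-(4-methoxyphenyl)-4-oxochromen-8-yl]acetaldehyde F10. Pinnick oxidation (NaClO2, NaH2PO4, 2-methylbut-2-ene, t-BuOH/H2O) gives 2-[5,7-bis(benzyloxy)-2-(4-methoxyphenyl)-4-oxochromen-8-yl]acetic acid F11, and esterification with Me3SiCHN2 (toluene/MeOH) gives 4.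

Further compounds
F1 | step 7 | 5,7-bis(benzyloxy)-2-(4-methoxyphenyl)-8-(4,4,5,5-tetramethyl-1,3,2-dioxaborolan-2-yl)chromen-4-one | COc1ccc(-c2cc(=O)c3c(OCc4ccccc4)cc(OCc4ccccc4)c(B4OC(C)(C)C(C)(C)O4)c3o2)cc1
F2 | step 7 | 7-(benzyloxy)-2-[4-(benzyloxy)phenyl]-5-hydroxychromen-4-one | O=c1cc(-c2ccc(OCc3ccccc3)cc2)oc2cc(OCc3ccccc3)cc(O)c12
F3 | step 7 | 7-(benzyloxy)-2-[4-(benzyloxy)phenyl]-5-hydroxy-6-iodochromen-4-one | O=c1cc(-c2ccc(OCc3ccccc3)cc2)oc2cc(OCc3ccccc3)c(I)c(O)c12
F4 | step 7 | 5,7-bis(benzyloxy)-2-[4-(benzyloxy)phenyl]-6-iodochromen-4-one | O=c1cc(-c2ccc(OCc3ccccc3)cc2)oc2cc(OCc3ccccc3)c(I)c(OCc3ccccc3)c12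
F5 | step 7 | 5,7-bis(benzyloxy)-8-{5,7-bis(benzyloxy)-2-[4-(benzyloxy)phenyl]-4-oxochromen-6-yl}-2-(4-methoxyphenyl)chromen-4-one | COc1ccc(-c2cc(=O)c3c(OCc4ccccc4)cc(OCc4ccccc4)c(-c4c(OCc5ccccc5)cc5oc(-c6ccc(OCc7ccccc7)cc6)cc(=O)c5c4OCc4ccccc4)c3o2)cc1
F6 | step 6 | methyl 3-{6-[4-(benzyloxy)phenyl]-2-methyl-4-oxopyran-3-yl}-3-oxopropanoate | COC(=O)CC(=O)c1c(C)oc(-c2ccc(OCc3ccccc3)cc2)cc1=O
F7 | step 3 | 5-hydroxy-2-(4-methoxyphenyl)-7-(prop-2-enyloxy)chromen-4-one | COc1ccc(-c2cc(=O)c3c(O)cc(OCC=C)cc3o2)cc1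
F8 | step 3 | 5,7-dihydroxy-2-(4-methoxyphenyl)-8-(prop-2-enyl)chromen-4-one | COc1ccc(-c2cc(=O)c3c(O)cc(O)c(CC=C)c3o2)cc1
F9 | step 3 | 5,7-bis(benzyloxy)-2-(4-methoxyphenyl)-8-(prop-2-enyl)chromen-4-one | COc1ccc(-c2cc(=O)c3c(OCc4ccccc4)cc(OCc4ccccc4)c(CC=C)c3o2)cc1
F10 | step 3 | 2-[5,7-bis(benzyloxy)-2-(4-methoxyphenyl)-4-oxochromen-8-yl]acetaldehyde | COc1ccc(-c2cc(=O)c3c(OCc4ccccc4)cc(OCc4ccccc4)c(CC=O)c3o2)cc1
F11 | step 3 | 2-[5,7-bis(benzyloxy)-2-(4-methoxyphenyl)-4-oxochromen-8-yl]acetic acid | COc1ccc(-c2cc(=O)c3c(OCc4ccccc4)cc(OCc4ccccc4)c(CC(=O)O)c3o2)cc1
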